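## Structural features

Maackiaflavanone A is a flavanone. Benzene ring A (C4a, C5–C8, C8a) is fused to the dihydropyranone ring C (O1, C2, C3, C4=O). C2 carries ring B, which is fused across C4′–C5′ to a 2,2-dimethyl-2H-pyran whose oxygen sits on C4′. Ring A is pentasubstituted: a chelated hydroxyl at C5, a methoxy group at C7 and a prenyl group at C8, so that O1 on C8a is flanked by C8 and the ring-fusion carbon C4a. Ring B has a free hydroxyl at C2′. The only stereocentre is C2 (S), with no neighbouring stereocentre to relay from. It is benzylic to a ring that has oxygen both ortho and para, and it is beta to the C4 carbonyl. C2 is therefore labile in two ways: base opens ring C by retro-oxa-Michael reaction to the chalcone, and acid can ionise the C2–O1 bond. The prenyl and chromene double bonds are sensitive to acid, free borane, hydrogenation and electrophiles, which excludes benzyl ethers and BH3. The real difficulties are the configuration at C2 and its survival, the placing of three different oxygen substituents and the prenyl group on ring A, and the linear (not angular) fusion of the pyran on ring B. The key step exploits the fact that O1 is an aryl ether oxygen on C8a: with a triflate on C8a, O1 can be brought in as the oxygen of a C2 carbinol made by ketone reduction, and the O1–C8a bond forms at the aromatic carbon while the C2–O bond is never touched.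

## Logic of the disconnections

**20 to 19.** The two O–CH2 acetal bonds on O5 and O2′ are cut last. Both phenols must stay masked through enolate, hydride, palladium, fluoride and periodinane chemistry, and an acetal is the only mask that survives all of these and does not need hydrogenation. Nothing is gained in skeleton. The demand is a deprotection that neither ionises C2–O1 nor adds to the two olefins.

**19 to 18 to 17.** The C4 carbonyl is taken back to a carbinol and then to its silyl ether (C4=O, then O–Si). A C4 ketone present before ring C is closed would be a beta-hydroxy ketone, open to retro-aldol cleavage and dehydration. The gain is a spectator at C4 whose configuration does not matter. The demand is desilylation and oxidation under conditions that are neither acidic nor strongly basic.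

**17 to 16.** The O1–C8a bond is cut. Cutting at the aryl carbon, not at C2, leaves the C2–O bond intact in the forward step, so C2 cannot ionise. Ring C opens to an acyclic 1,3-dioxygenated diarylpropane with one stereocentre that matters. The forward step must make C–O reductive elimination faster than beta-hydride elimination, and the triflate must survive the base until the metal has inserted.

**16 to 15.** The C2–H bond is cut, turning the carbinol into a ketone. The stereocentre becomes a prochiral aryl ketone. The demand is a catalyst-controlled reduction that works on both enantiomers of racemic 15 and uses a hydride source that spares the prenyl and chromene double bonds.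

**15 to 14 to 12 and 6.** The O–Si bond and then the C3–C4 bond are cut (aldol). This splits the molecule into two aromatic halves of similar size. The demand is a kinetic enolate addition that is faster than any attack on the triflate sulfur, with a cold quench to prevent retro-aldol reaction.

**6 to 5 to 4 to 3 to 1 and 2.** The O–S, O–CH2 and O–CH3 bonds and the C8–C1″ bond of the prenyl group are cut in turn. The three hydroxyls of 3 differ in acidity and hindrance, so they can be addressed one after the other, and C3 and C5 of 1 are equivalent. The gain is a symmetric commercial trihydroxy aldehyde. The demand is site selectivity in each of the three O-functionalisations.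

**12 to 10 to 9 to 7 and 8.** The aryl–acyl bond is cut (bromine–lithium exchange and acylation), then the O–CH2 bond, then the pyran ring (chromene C4–C4a and O1–C2). A pyran annulation on an ortho-hydroxy aryl ketone would be steered by the chelate to the carbon between the two oxygens and give the angular isomer. In 7 the bromine occupies the future acyl position instead, so no chelate biases the ring, and the bromine later serves as the handle for the acetyl group. The demand is annulation at C6 of 7 and not at C2 between the hydroxyls.

## Other disconnections considered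

**Alternative 1:** The cut removes C4a–C4, C4–C3 and O1–C2 together. Ring C would be assembled from the iodophenol A1 (2-iodo-5-methoxy-3-(methoxymethoxy)-6-prenylphenol), carbon monoxide A2 and the ring B alkyne A3 (6-ethynyl-7-(methoxymethoxy)-2,2-dimethyl-2H-chromene). In the forward step a palladium-catalysed carbonylative alkynylation of A1 would give an alkynone, which the amine base should close in the 6-endo mode to the flavone A4.

- In its favour: three bonds and a ring form in one operation. C4 arrives as the ketone, so the silyl ether, desilylation and oxidation of the chosen plan are not needed. The phenol oxygen of ring A becomes O1 directly, without a triflate. On convergence and bond count this alternative is better than the chosen plan, and A1 and A3 are about as accessible as 6 and 12.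
- Against it here: A4 is flat at C2. The stereocentre would have to be made afterwards by enantioselective 1,4-reduction of a vinylogous ester, in the presence of the prenyl and chromene olefins, giving a product (19) that can re-open by retro-oxa-Michael reaction under hydridic or basic conditions. 5-exo closure to an aurone and the handling of a toxic gas are further drawbacks. Iodination to A1 has a site-selectivity problem of the same kind as ring A in the chosen plan.
- Comparison: the alternative is shorter up to the tricyclic core. The chosen plan is stronger on the decisive point, because C2 is set by a well-understood ketone reduction and carried through a ring closure that retains it by mechanism.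

**Alternative 2:** The cut removes C5–C6, C7–C8 and C4a–C5, so ring A is built onto a preformed chiral ring C. The acid chloride A5, a (2S)-2-aryl-2,3-dihydro-4H-pyran-4-one with a 1-chlorocarbonyl-4-methylpent-3-enyl group on C6, would be dehydrochlorinated by a tertiary amine to the vinylketene A6. A6 should add methoxyacetylene A7 by (2+2) cycloaddition, and four-electron ring opening followed by six-electron electrocyclisation and tautomerisation would give the 2′-O-MOM ether A8 (Danheiser-type benzannulation).

- In its favour: the mechanism places the free C5 hydroxyl, the C7 methoxy group and the C8 prenyl group unambiguously, so no differentiation of three phenols is needed. On ring A regiochemistry it is better than the chosen plan. The stereocentre sits in a dihydropyranone of a type for which catalytic asymmetric hetero-Diels–Alder chemistry is well developed, which makes it the equal of the chosen plan in how C2 is set. The C4 ketone is already present and only one protecting group remains.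
- Against it here: A5 has an enolisable C3 next to C2 and is a beta-alkoxy enone. Amine base and the heat normally needed to open the cyclobutenone invite retro-oxa-Michael opening and loss of configuration. The vinyl part of A6 is an electron-poor enone double bond, so ketene dimerisation and gamma-deprotonation can compete. A7 is volatile and hazardous. A5 itself needs a long synthesis.
- Comparison: the structural logic for ring A is more elegant. The mechanism is more demanding, since several pericyclic events run in one pot on a stereochemically labile substrate. The overall step count is probably equal or higher.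

**Alternative 3:** The cut removes C3–C4 and O1–C2. The salicylaldehyde A9 (the silyl analogue of 5) would be ionised with an orthoformate and a chiral phosphoric acid to the 4-methoxy o-quinone methide A10. A10 should undergo (4+2) cycloaddition with the ring B styrene A11 to give the 4-methoxyflavan A12.

- In its favour: ring C and the C2 stereocentre come from one step that joins two fragments of the size of 5 and 12. No triflate and no transition metal are needed. The electron-rich styrene is electronically well matched to the electron-poor heterodiene. On step economy this alternative is clearly better than the chosen plan.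
- Against it here: asymmetric induction rests on ion pairing of the chiral phosphate with A10 in an intermolecular reaction with a styrene that offers no hydrogen-bond donor. With such an electron-rich styrene the addition is likely to be stepwise through a C2 benzylic cation, and the same acid can re-ionise C2–O1 of A12. A11 has a second styrene-type double bond in its pyran ring and A9 has a prenyl olefin, both possible competing 2π partners. Aryl silyl ethers must survive the acid. The C4 methyl ether must later be turned into the ketone on an acid-labile flavan.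
- Comparison: the ring A problem is the same as in the chosen plan (equal). Mechanistically the chosen plan separates creation of the stereocentre from ring closure, while the alternative merges them under conditions that can scramble C2.

Key step: step 11

Assumption: the carbon that becomes C4 is carried as a mixture of both configurations from 14 to 18, because it is flattened to the carbonyl in 19. Compounds 14 and 15 are racemic; 16 to 18 are pairs of epimers with uniform (S) configuration at the carbinol or C2 centre.

## Steps

Step 1
Reactants: 1 2,4,6-trihydroxybenzaldehyde; 2 prenyl bromide (1-bromo-3-methylbut-2-ene)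
Product: 3 2,4,6-trihydroxy-3-(3-methylbut-2-en-1-yl)benzaldehyde
Conditions: DBU (1.0 equiv), THF, 0 °C → rt
Reagents that add atoms: none
Why: C-alkylation of a phloroglucinol-type phenoxide by an allylic bromide; C3 and C5 of 1 are equivalent, so only one mono-C-prenyl isomer can form, and 2 is kept limiting to hold back double alkylation and O-alkylation.

Step 2
Reactants: 3 2,4,6-trihydroxy-3-(3-methylbut-2-en-1-yl)benzaldehyde
Product: 4 2,6-dihydroxy-4-methoxy-3-(3-methylbut-2-en-1-yl)benzaldehyde
Conditions: Me2SO4 (1.0 equiv), K2CO3 (1.0 equiv), acetone, rt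
Reagents that add atoms: dimethyl sulfate, COS(=O)(=O)OC
Why: Williamson methylation with one equivalent of weak base; the C4 hydroxyl is para to the formyl group and not held in the hydrogen bond to the carbonyl, so it is the most acidic and should be alkylated first.

Step 3
Reactants: 4 2,6-dihydroxy-4-methoxy-3-(3-methylbut-2-en-1-yl)benzaldehyde
Product: 5 2-hydroxy-4-methoxy-6-(methoxymethoxy)-3-(3-methylbut-2-en-1-yl)benzaldehyde
Conditions: MOMCl (1.1 equiv), iPr2NEt, CH2Cl2, 0 °C
Reagents that add atoms: chloromethyl methyl ether, COCCl
Why: O-alkylation of the less hindered of the two ortho hydroxyls (C6–OH has a hydrogen neighbour, C2–OH is flanked by the prenyl group); after mono-alkylation the remaining hydroxyl is locked in the hydrogen bond to the formyl oxygen and should resist a second alkylation.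

Step 4
Reactants: 5 2-hydroxy-4-methoxy-6-(methoxymethoxy)-3-(3-methylbut-2-en-1-yl)benzaldehyde
Product: 6 2-formyl-5-methoxy-3-(methoxymethoxy)-6-(3-methylbut-2-en-1-yl)phenyl trifluoromethanesulfonate
Conditions: Tf2O, pyridine, CH2Cl2, −20 → 0 °C
Reagents that add atoms: trifluoromethanesulfonic anhydride, O=S(=O)(OS(=O)(=O)C(F)(F)F)C(F)(F)F
Why: O-sulfonylation of the only free phenol through the N-triflylpyridinium salt; the pyridine buffer protects the MOM ether and the prenyl olefin from triflic acid.

Step 5
Reactants: 7 4-bromoresorcinol (4-bromobenzene-1,3-diol); 8 3-methyl-2-butenal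
Product: 9 6-bromo-2,2-dimethyl-2H-chromen-7-ol
Conditions: ethylenediammonium diacetate (10 mol %), toluene, reflux
Reagents that add atoms: none
Why: domino Knoevenagel-type condensation and 6π oxa-electrocyclisation of a resorcinol with an enal; C6 of 7 (ortho to one hydroxyl, para to the other) is the unhindered nucleophilic carbon, and without an ortho-acyl chelate nothing biases the reaction towards C2 between the hydroxyls, so the linear 7-hydroxy chromene with bromine at C6 should form.

Step 6
Reactants: 9 6-bromo-2,2-dimethyl-2H-chromen-7-ol
Product: 10 6-bromo-7-(methoxymethoxy)-2,2-dimethyl-2H-chromene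
Conditions: MOMCl, iPr2NEt, CH2Cl2, 0 °C → rt
Reagents that add atoms: chloromethyl methyl ether, COCCl
Why: standard acetal protection of a phenol; the MOM oxygen later stabilises the ortho aryllithium by chelation.

Step 7
Reactants: 10 6-bromo-7-(methoxymethoxy)-2,2-dimethyl-2H-chromene
Product: 12 1-[7-(methoxymethoxy)-2,2-dimethyl-2H-chromen-6-yl]ethan-1-one, via aryllithium 11 (not isolated)
Conditions: n-BuLi, THF, −78 °C; then MeC(O)N(OMe)Me, −78 → 0 °C; aq NH4Cl
Reagents that add atoms: N-methoxy-N-methylacetamide, CC(=O)N(C)OC
Why: bromine–lithium exchange is faster than deprotonation and fixes the metal at C6; the Weinreb amide gives a stable tetrahedral chelate that releases the methyl ketone only on work-up (Weinreb ketone synthesis), so the acetyl group lands on the linear position that electrophilic acylation or directed metalation would not reach reliably.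

Step 8
Reactants: 12 1-[7-(methoxymethoxy)-2,2-dimethyl-2H-chromen-6-yl]ethan-1-one; 6 2-formyl-5-methoxy-3-(methoxymethoxy)-6-(3-methylbut-2-en-1-yl)phenyl trifluoromethanesulfonate
Product: 14 racemic 2-{1-hydroxy-3-[7-(methoxymethoxy)-2,2-dimethyl-2H-chromen-6-yl]-3-oxopropyl}-5-methoxy-3-(methoxymethoxy)-6-(3-methylbut-2-en-1-yl)phenyl trifluoromethanesulfonate, via lithium enolate 13 (not isolated)
Conditions: LiN(iPr)2, THF, −78 °C; then 6, −78 °C; AcOH quench at −78 °C
Reagents that add atoms: none
Why: directed aldol addition of the kinetic lithium enolate to a non-enolisable aldehyde; the triflate has no ortho hydrogen, so the amide base cannot cause aryne formation or thia-Fries rearrangement, and the cold acidic quench prevents retro-aldol cleavage and dehydration. The new carbinol is formed racemic on purpose because it becomes the C4 carbonyl.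

Step 9
Reactants: 14 racemic aldol adduct
Product: 15 racemic 2-{1-[(tert-butyldimethylsilyl)oxy]-3-[7-(methoxymethoxy)-2,2-dimethyl-2H-chromen-6-yl]-3-oxopropyl}-5-methoxy-3-(methoxymethoxy)-6-(3-methylbut-2-en-1-yl)phenyl trifluoromethanesulfonate
Conditions: TBSOTf, 2,6-lutidine, CH2Cl2, −78 °C
Reagents that add atoms: tert-butyldimethylsilyl trifluoromethanesulfonate, CC(C)(C)[Si](C)(C)OS(=O)(=O)C(F)(F)F
Why: silyl triflate with a hindered pyridine base silylates the crowded benzylic aldol hydroxyl at low temperature without retro-aldol cleavage (standard protection of aldol adducts); the silyl ether later blocks dehydration, retro-aldol reaction and alkoxide chelation to palladium.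

Step 10
Reactants: 15 racemic beta-silyloxy ketone
Product: 16 2-{(3S)-1-[(tert-butyldimethylsilyl)oxy]-3-hydroxy-3-[7-(methoxymethoxy)-2,2-dimethyl-2H-chromen-6-yl]propyl}-5-methoxy-3-(methoxymethoxy)-6-(3-methylbut-2-en-1-yl)phenyl trifluoromethanesulfonate (both C1 epimers)
Conditions: (R)-2-methyl-CBS-oxazaborolidine [(3aR)-1-methyl-3,3-diphenyltetrahydro-1H,3H-pyrrolo[1,2-c][1,3,2]oxazaborole] (20 mol %), catecholborane, toluene, −78 → −40 °C; MeOH
Reagents that add atoms: none
Why: Corey–Bakshi–Shibata reduction; the ketone binds the catalyst boron with the large aryl group away from the ring substituent, and hydride from the nitrogen-bound borane goes to the Re face, which gives the (S)-carbinol with the (R)-catalyst. Catecholborane replaces BH3 because it does not hydroborate the prenyl or chromene double bonds at low temperature, and the remote racemic silyloxy centre should leave the reaction under catalyst control for both enantiomers of 15.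

Step 11
Reactants: 16 (3S)-carbinol aryl triflate (both C1 epimers)
Product: 17 tert-butyl{[(2S)-7-methoxy-5-(methoxymethoxy)-2-[7-(methoxymethoxy)-2,2-dimethyl-2H-chromen-6-yl]-8-(3-methylbut-2-en-1-yl)-3,4-dihydro-2H-chromen-4-yl]oxy}dimethylsilane (both C4 epimers)
Conditions: Pd(OAc)2 (5 mol %), 2-(di-tert-butylphosphino)-1,1′-binaphthyl (7.5 mol %), Cs2CO3 (1.5 equiv), toluene, 80 °C
Reagents that add atoms: none
Why: zerovalent palladium, formed from Pd(OAc)2 and the phosphine, inserts into the C8a–OTf bond of 16; Cs2CO3 then deprotonates the coordinated C2 hydroxyl to give a seven-membered aryl(alkoxo) chelate of divalent palladium, and C–O reductive elimination releases 17 and regenerates the zerovalent metal. The closest known reaction type is the palladium-catalysed cyclisation of aryl halides and sulfonates bearing tethered secondary alcohols to chromans with di-tert-butyl(biaryl)phosphines (intramolecular Buchwald–Hartwig etherification). Ring C closes as a six-membered ring by reductive elimination at the metal, formally a 6-exo attack of the C2 oxygen on C8a, and not by substitution at carbon. No stereocentre is created: C2 keeps the (S) configuration because its C–O bond is never broken and the benzylic carbon never becomes cationic. The step needs reductive elimination to outrun beta-hydride elimination of the secondary alkoxide, which the bulky electron-rich phosphine enforces by crowding the metal. It also needs the triflate to survive the base: C8a has no ortho hydrogen (C8 carries the prenyl group, C4a the side chain), so aryne formation and anionic thia-Fries rearrangement are excluded, and the weak, poorly soluble carbonate keeps S–O cleavage slow. The C4 oxygen is silylated so that it can neither form a five-membered alkoxide chelate that would pass a hydride to the metal nor ionise, and both C4 epimers can cyclise because C4 is a spectator.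

Step 12
Reactants: 17 (2S)-flavan-4-yl silyl ether (both C4 epimers)
Product: 18 (2S)-7-methoxy-5-(methoxymethoxy)-2-[7-(methoxymethoxy)-2,2-dimethyl-2H-chromen-6-yl]-8-(3-methylbut-2-en-1-yl)-3,4-dihydro-2H-chromen-4-ol (both C4 epimers)
Conditions: Bu4NF, THF, 0 °C → rt; aq NH4Cl
Reagents that add atoms: none
Why: fluoride cleaves the secondary alkyl silyl ether by forming the strong Si–F bond; aryl MOM ethers and both olefins are inert, and the mildly basic medium avoids ionisation of the electron-rich benzylic C4 carbinol.

Step 13
Reactants: 18 (2S)-flavan-4-ol (both C4 epimers)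
Product: 19 (2S)-7-methoxy-5-(methoxymethoxy)-2-[7-(methoxymethoxy)-2,2-dimethyl-2H-chromen-6-yl]-8-(3-methylbut-2-en-1-yl)-2,3-dihydro-4H-chromen-4-one
Conditions: Dess–Martin periodinane, NaHCO3, CH2Cl2, 0 °C → rt
Reagents that add atoms: none
Why: Dess–Martin oxidation of a benzylic carbinol under hydrogen carbonate buffer; the near-neutral conditions avoid acid ionisation at C4 or C2 and base-induced retro-oxa-Michael opening, and both C4 epimers converge on one ketone.

Step 14
Reactants: 19 (2S)-flavanone bis-MOM ether
Product: 20 maackiaflavanone A, (2S)-5-hydroxy-2-(7-hydroxy-2,2-dimethyl-2H-chromen-6-yl)-7-methoxy-8-(3-methylbut-2-en-1-yl)-2,3-dihydro-4H-chromen-4-one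
Conditions: TMSOTf, 2,2′-bipyridyl, CH2Cl2, 0 °C → rt; then H2O
Reagents that add atoms: none
Why: a silyl triflate tamed by 2,2′-bipyridyl converts aryl MOM ethers into aryl silyl ethers and N-(methoxymethyl)pyridinium salts, both of which hydrolyse when water is added (mild MOM cleavage for acid-sensitive substrates); the medium stays buffered, so the C2–O1 bond, the prenyl group and the chromene should not meet strong Brønsted acid, and the C5 ether next to the carbonyl should cleave most readily.

## Compound list

1 | 2,4,6-trihydroxybenzaldehyde | O=Cc1c(O)cc(O)cc1O | starting material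
2 | prenyl bromide (1-bromo-3-methylbut-2-ene) | CC(C)=CCBr | starting material
3 | 2,4,6-trihydroxy-3-(3-methylbut-2-en-1-yl)benzaldehyde | O=Cc1c(O)cc(O)c(CC=C(C)C)c1O | intermediate
4 | 2,6-dihydroxy-4-methoxy-3-(3-methylbut-2-en-1-yl)benzaldehyde | COc1cc(O)c(C=O)c(O)c1CC=C(C)C | intermediate
5 | 2-hydroxy-4-methoxy-6-(methoxymethoxy)-3-(3-methylbut-2-en-1-yl)benzaldehyde | COc1cc(OCOC)c(C=O)c(O)c1CC=C(C)C | intermediate
6 | 2-formyl-5-methoxy-3-(methoxymethoxy)-6-(3-methylbut-2-en-1-yl)phenyl trifluoromethanesulfonate | COc1cc(OCOC)c(C=O)c(OS(=O)(=O)C(F)(F)F)c1CC=C(C)C | intermediate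
7 | 4-bromoresorcinol (4-bromobenzene-1,3-diol) | Oc1ccc(Br)c(O)c1 | starting material
8 | 3-methyl-2-butenal | CC(C)=CC=O | starting material
9 | 6-bromo-2,2-dimethyl-2H-chromen-7-ol | CC1(C)C=Cc2cc(Br)c(O)cc2O1 | intermediate
10 | 6-bromo-7-(methoxymethoxy)-2,2-dimethyl-2H-chromene | COCOc1cc2c(cc1Br)C=CC(C)(C)O2 | intermediate
11 | [7-(methoxymethoxy)-2,2-dimethyl-2H-chromen-6-yl]lithium | [Li]c1cc2c(cc1OCOC)OC(C)(C)C=C2 | intermediate (not isolated)
12 | 1-[7-(methoxymethoxy)-2,2-dimethyl-2H-chromen-6-yl]ethan-1-one | CC(=O)c1cc2c(cc1OCOC)OC(C)(C)C=C2 | intermediate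
13 | lithium 1-[7-(methoxymethoxy)-2,2-dimethyl-2H-chromen-6-yl]ethen-1-olate | [Li]OC(=C)c1cc2c(cc1OCOC)OC(C)(C)C=C2 | intermediate (not isolated)
14 | racemic 2-{1-hydroxy-3-[7-(methoxymethoxy)-2,2-dimethyl-2H-chromen-6-yl]-3-oxopropyl}-5-methoxy-3-(methoxymethoxy)-6-(3-methylbut-2-en-1-yl)phenyl trifluoromethanesulfonate | COc1cc(OCOC)c(C(O)CC(=O)c2cc3c(cc2OCOC)OC(C)(C)C=C3)c(OS(=O)(=O)C(F)(F)F)c1CC=C(C)C | intermediate
15 | racemic 2-{1-[(tert-butyldimethylsilyl)oxy]-3-[7-(methoxymethoxy)-2,2-dimethyl-2H-chromen-6-yl]-3-oxopropyl}-5-methoxy-3-(methoxymethoxy)-6-(3-methylbut-2-en-1-yl)phenyl trifluoromethanesulfonate | COc1cc(OCOC)c(C(O[Si](C)(C)C(C)(C)C)CC(=O)c2cc3c(cc2OCOC)OC(C)(C)C=C3)c(OS(=O)(=O)C(F)(F)F)c1CC=C(C)C | intermediate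
16 | 2-{(3S)-1-[(tert-butyldimethylsilyl)oxy]-3-hydroxy-3-[7-(methoxymethoxy)-2,2-dimethyl-2H-chromen-6-yl]propyl}-5-methoxy-3-(methoxymethoxy)-6-(3-methylbut-2-en-1-yl)phenyl trifluoromethanesulfonate, both C1 epimers | COc1cc(OCOC)c(C(O[Si](C)(C)C(C)(C)C)C[C@H](O)c2cc3c(cc2OCOC)OC(C)(C)C=C3)c(OS(=O)(=O)C(F)(F)F)c1CC=C(C)C | intermediate
17 | tert-butyl{[(2S)-7-methoxy-5-(methoxymethoxy)-2-[7-(methoxymethoxy)-2,2-dimethyl-2H-chromen-6-yl]-8-(3-methylbut-2-en-1-yl)-3,4-dihydro-2H-chromen-4-yl]oxy}dimethylsilane, both C4 epimers | COc1cc(OCOC)c2c(c1CC=C(C)C)O[C@H](c1cc3c(cc1OCOC)OC(C)(C)C=C3)CC2O[Si](C)(C)C(C)(C)C | intermediate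
18 | (2S)-7-methoxy-5-(methoxymethoxy)-2-[7-(methoxymethoxy)-2,2-dimethyl-2H-chromen-6-yl]-8-(3-methylbut-2-en-1-yl)-3,4-dihydro-2H-chromen-4-ol, both C4 epimers | COc1cc(OCOC)c2c(c1CC=C(C)C)O[C@H](c1cc3c(cc1OCOC)OC(C)(C)C=C3)CC2O | intermediate
19 | (2S)-7-methoxy-5-(methoxymethoxy)-2-[7-(methoxymethoxy)-2,2-dimethyl-2H-chromen-6-yl]-8-(3-methylbut-2-en-1-yl)-2,3-dihydro-4H-chromen-4-one | COc1cc(OCOC)c2c(c1CC=C(C)C)O[C@H](c1cc3c(cc1OCOC)OC(C)(C)C=C3)CC2=O | intermediate
20 | maackiaflavanone A, (2S)-5-hydroxy-2-(7-hydroxy-2,2-dimethyl-2H-chromen-6-yl)-7-methoxy-8-(3-methylbut-2-en-1-yl)-2,3-dihydro-4H-chromen-4-one | COc1cc(O)c2c(c1CC=C(C)C)O[C@H](c1cc3c(cc1O)OC(C)(C)C=C3)CC2=O | target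

## Step count and least certain steps

Total step count: 14. Longest linear sequence: 11 steps (steps 1–4 and 8–14, from 1); the ring B branch (steps 5–7) joins at step 8. The enantiomeric purity of 20 is fixed in step 10 and must be carried through steps 11–14.

**Step 11 (key step).** Oxidative addition at C8a is slowed by two ortho substituents and an electron-rich ring, so slower side processes get time to compete:
- cleavage of the S–O bond by carbonate or by the C2 alkoxide; triflyl transfer to the alkoxide followed by substitution at C2 would cost configuration;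
- migration of the silyl group from the C4 oxygen to the C2 alkoxide, which frees a C4 alkoxide that can chelate the metal and pass on a hydride, reducing the C–O bond at C8a to C–H;
- beta-hydride elimination at C2, which would return the ketone.

Fallback: ring closure at the other end of O1 by substitution with inversion. It sets out from 15, which would be reduced with the enantiomeric (S)-oxazaborolidine and catecholborane to the (3R)-carbinol aryl triflate F1. The triflate would be cleaved with aqueous tetraethylammonium hydroxide in dioxane to the (3R)-carbinol phenol F2; the silyl group should stay on the alkyl oxygen because the phenoxide is the more stable anion. Mitsunobu cyclisation (PPh3, diisopropyl azodicarboxylate, toluene, 0 °C) should then close O1–C2 with inversion and rejoin the route at 17. Its weakness is partial ionisation at the electron-rich benzylic carbon, which is why it is only the fallback.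

**Step 3.** Alkylation may not discriminate cleanly between the two ortho hydroxyls of 4, giving the isomer that would end as a 6-prenyl flavanone. Upstream of it, step 1 can suffer from O-alkylation and double alkylation, and step 2 from methylation at an ortho hydroxyl.

Fallback: fix the regiochemistry by a para-Claisen rearrangement instead of by selective alkylation. It sets out from 1, which would be mono-methylated at the para hydroxyl (Me2SO4, K2CO3, acetone) to the symmetric 2,6-dihydroxy-4-methoxybenzaldehyde F3. One of its two equivalent hydroxyls would be sulfonylated (Tf2O, one equivalent, pyridine) to 2-formyl-3-hydroxy-5-methoxyphenyl trifluoromethanesulfonate F4. O-Alkylation with 2 (K2CO3, acetone) should give the prenyl ether 2-formyl-5-methoxy-3-[(3-methylbut-2-en-1-yl)oxy]phenyl trifluoromethanesulfonate F5. Heating in N,N-diethylaniline should move the prenyl group by Claisen and then Cope rearrangement to the carbon para to the ether oxygen, between the triflate and the methoxy group, giving 2-formyl-3-hydroxy-5-methoxy-6-(3-methylbut-2-en-1-yl)phenyl trifluoromethanesulfonate F6. Protection with MOMCl and iPr2NEt rejoins the route at 6. Arrest at the ortho position as the reverse-prenyl isomer is the risk of this variant.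

**Step 5.** The annulation may take place in part at C2 of 7, between the hydroxyls, or twice, and the isomers may be hard to separate.

Fallback: bring in the carbon substituent after the pyran ring by ortho-formylation. It sets out from 8, which would be condensed under the same conditions with purchased resorcinol F7 to 2,2-dimethyl-2H-chromen-7-ol F8. Casnati–Skattebøl formylation (MgCl2, Et3N, paraformaldehyde, MeCN, reflux) should go to the less hindered ortho carbon and give 7-hydroxy-2,2-dimethyl-2H-chromene-6-carbaldehyde F9. MOMCl and iPr2NEt would give 7-(methoxymethoxy)-2,2-dimethyl-2H-chromene-6-carbaldehyde F10, MeMgBr in THF the carbinol 1-[7-(methoxymethoxy)-2,2-dimethyl-2H-chromen-6-yl]ethan-1-ol F11, and Dess–Martin oxidation rejoins the route at 12. This costs two more steps.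

**Step 10.** The hindered ortho-alkoxy aryl ketone may be reduced slowly by catecholborane, and for one enantiomer of racemic 15 the remote silyloxy centre may oppose the catalyst, so that facial selectivity and with it the enantiomeric purity of 20 drops.

Fallback: a different mode of hydride delivery, Noyori–Ikariya transfer hydrogenation with RuCl[(S,S)-TsDPEN](p-cymene) and HCO2H/Et3N. This outer-sphere metal–ligand bifunctional mechanism does not touch isolated olefins and gives (S)-carbinols from aryl alkyl ketones. It sets out from 15 and comes back at 16; no new compound arises (F0).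

**Step 14.** Silyl activation of the C4 carbonyl or of O1 could open ring C reversibly and erode C2, and traces of triflic acid could add to the prenyl or chromene double bond.

Fallback: unmask the phenols before the beta-aryloxy ketone exists. It sets out from 17, which under the same TMSOTf/2,2′-bipyridyl conditions should give the diphenol (2S)-4-[(tert-butyldimethylsilyl)oxy]-2-(7-hydroxy-2,2-dimethyl-2H-chromen-6-yl)-7-methoxy-8-(3-methylbut-2-en-1-yl)-3,4-dihydro-2H-chromen-5-ol F12. Bu4NF in THF would give the triol (2S)-2-(7-hydroxy-2,2-dimethyl-2H-chromen-6-yl)-7-methoxy-8-(3-methylbut-2-en-1-yl)-3,4-dihydro-2H-chromene-4,5-diol F13. Oxidation of the benzylic carbinol with activated MnO2 in CH2Cl2, which tolerates free phenols, rejoins the route at 20.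

## Further compounds

F1 | step 11 | 2-{(3R)-1-[(tert-butyldimethylsilyl)oxy]-3-hydroxy-3-[7-(methoxymethoxy)-2,2-dimethyl-2H-chromen-6-yl]propyl}-5-methoxy-3-(methoxymethoxy)-6-(3-methylbut-2-en-1-yl)phenyl trifluoromethanesulfonate, both C1 epimers | COc1cc(OCOC)c(C(O[Si](C)(C)C(C)(C)C)C[C@@H](O)c2cc3c(cc2OCOC)OC(C)(C)C=C3)c(OS(=O)(=O)C(F)(F)F)c1CC=C(C)C
F2 | step 11 | 2-{(3R)-1-[(tert-butyldimethylsilyl)oxy]-3-hydroxy-3-[7-(methoxymethoxy)-2,2-dimethyl-2H-chromen-6-yl]propyl}-5-methoxy-3-(methoxymethoxy)-6-(3-methylbut-2-en-1-yl)phenol, both C1 epimers | COc1cc(OCOC)c(C(O[Si](C)(C)C(C)(C)C)C[C@@H](O)c2cc3c(cc2OCOC)OC(C)(C)C=C3)c(O)c1CC=C(C)C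
F3 | step 3 | 2,6-dihydroxy-4-methoxybenzaldehyde | COc1cc(O)c(C=O)c(O)c1
F4 | step 3 | 2-formyl-3-hydroxy-5-methoxyphenyl trifluoromethanesulfonate | COc1cc(O)c(C=O)c(OS(=O)(=O)C(F)(F)F)c1
F5 | step 3 | 2-formyl-5-methoxy-3-[(3-methylbut-2-en-1-yl)oxy]phenyl trifluoromethanesulfonate | COc1cc(OCC=C(C)C)c(C=O)c(OS(=O)(=O)C(F)(F)F)c1
F6 | step 3 | 2-formyl-3-hydroxy-5-methoxy-6-(3-methylbut-2-en-1-yl)phenyl trifluoromethanesulfonate | COc1cc(O)c(C=O)c(OS(=O)(=O)C(F)(F)F)c1CC=C(C)C
F7 | step 5 | resorcinol (purchased) | Oc1cccc(O)c1
F8 | step 5 | 2,2-dimethyl-2H-chromen-7-ol | CC1(C)C=Cc2ccc(O)cc2O1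
F9 | step 5 | 7-hydroxy-2,2-dimethyl-2H-chromene-6-carbaldehyde | CC1(C)C=Cc2cc(C=O)c(O)cc2O1
F10 | step 5 | 7-(methoxymethoxy)-2,2-dimethyl-2H-chromene-6-carbaldehyde | COCOc1cc2c(cc1C=O)C=CC(C)(C)O2
F11 | step 5 | 1-[7-(methoxymethoxy)-2,2-dimethyl-2H-chromen-6-yl]ethan-1-ol (racemic) | COCOc1cc2c(cc1C(C)O)C=CC(C)(C)O2
F0 | step 10 | none | none
F12 | step 14 | (2S)-4-[(tert-butyldimethylsilyl)oxy]-2-(7-hydroxy-2,2-dimethyl-2H-chromen-6-yl)-7-methoxy-8-(3-methylbut-2-en-1-yl)-3,4-dihydro-2H-chromen-5-ol, both C4 epimers | COc1cc(O)c2c(c1CC=C(C)C)O[C@H](c1cc3c(cc1O)OC(C)(C)C=C3)CC2O[Si](C)(C)C(C)(C)C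
F13 | step 14 | (2S)-2-(7-hydroxy-2,2-dimethyl-2H-chromen-6-yl)-7-methoxy-8-(3-methylbut-2-en-1-yl)-3,4-dihydro-2H-chromene-4,5-diol, both C4 epimers | COc1cc(O)c2c(c1CC=C(C)C)O[C@H](c1cc3c(cc1O)OC(C)(C)C=C3)CC2O
A1 | alternative 1 | 2-iodo-5-methoxy-3-(methoxymethoxy)-6-(3-methylbut-2-en-1-yl)phenol | COc1cc(OCOC)c(I)c(O)c1CC=C(C)C
A2 | alternative 1 | carbon monoxide | [C-]#[O+]
A3 | alternative 1 | 6-ethynyl-7-(methoxymethoxy)-2,2-dimethyl-2H-chromene | C#Cc1cc2c(cc1OCOC)OC(C)(C)C=C2
A4 | alternative 1 | 7-methoxy-5-(methoxymethoxy)-2-[7-(methoxymethoxy)-2,2-dimethyl-2H-chromen-6-yl]-8-(3-methylbut-2-en-1-yl)-4H-chromen-4-one | COc1cc(OCOC)c2c(c1CC=C(C)C)OC(c1cc3c(cc1OCOC)OC(C)(C)C=C3)=CC2=O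
A5 | alternative 2 | 2-{(2S)-2-[7-(methoxymethoxy)-2,2-dimethyl-2H-chromen-6-yl]-4-oxo-3,4-dihydro-2H-pyran-6-yl}-5-methylhex-4-enoyl chloride | O=C(Cl)C(CC=C(C)C)C1=CC(=O)C[C@@H](c2cc3c(cc2OCOC)OC(C)(C)C=C3)O1
A6 | alternative 2 | vinylketene, (2S)-2-[7-(methoxymethoxy)-2,2-dimethyl-2H-chromen-6-yl]-6-(5-methyl-1-oxohexa-1,4-dien-2-yl)-2,3-dihydro-4H-pyran-4-one | O=C=C(CC=C(C)C)C1=CC(=O)C[C@@H](c2cc3c(cc2OCOC)OC(C)(C)C=C3)O1
A7 | alternative 2 | methoxyacetylene | COC#C
A8 | alternative 2 | (2S)-maackiaflavanone A 2′-O-methoxymethyl ether | COc1cc(O)c2c(c1CC=C(C)C)O[C@H](c1cc3c(cc1OCOC)OC(C)(C)C=C3)CC2=O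
A9 | alternative 3 | 6-[(tert-butyldimethylsilyl)oxy]-2-hydroxy-4-methoxy-3-(3-methylbut-2-en-1-yl)benzaldehyde | COc1cc(O[Si](C)(C)C(C)(C)C)c(C=O)c(O)c1CC=C(C)C
A10 | alternative 3 | 4-methoxy o-quinone methide, 5-[(tert-butyldimethylsilyl)oxy]-3-methoxy-6-(methoxymethylidene)-2-(3-methylbut-2-en-1-yl)cyclohexa-2,4-dien-1-one | COC=C1C(=O)C(CC=C(C)C)=C(OC)C=C1O[Si](C)(C)C(C)(C)C
A11 | alternative 3 | tert-butyl[(6-ethenyl-2,2-dimethyl-2H-chromen-7-yl)oxy]dimethylsilane | C=Cc1cc2c(cc1O[Si](C)(C)C(C)(C)C)OC(C)(C)C=C2
A12 | alternative 3 | (2S,4S)-5-[(tert-butyldimethylsilyl)oxy]-2-{7-[(tert-butyldimethylsilyl)oxy]-2,2-dimethyl-2H-chromen-6-yl}-4,7-dimethoxy-8-(3-methylbut-2-en-1-yl)-3,4-dihydro-2H-chromene | COc1cc(O[Si](C)(C)C(C)(C)C)c2c(c1CC=C(C)C)O[C@H](c1cc3c(cc1O[Si](C)(C)C(C)(C)C)OC(C)(C)C=C3)C[C@@H]2OC
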